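## Structural features

The target is an isoflavan: ring A is fused to a pyran (O1, C2, C3, C4, C4a, C8a), and C3 carries ring B (2-hydroxy-3,4-dimethoxyphenyl). C6 of ring A bears a three-carbon chain: Cα is a diarylmethine carrying ring C (2,4-dihydroxyphenyl), Cβ is a secondary carbinol, and the third carbon is the benzylic CH2 of ring D (4-hydroxyphenyl); C7 bears a phenol. There are three stereocentres: C3 (R), isolated in the pyran, and the adjacent pair Cα (R) and Cβ (R). The fragile groups are the five phenols (two resorcinol-type rings that oxidise easily), the doubly benzylic Cα–H, and the Cβ hydroxyl, which can eliminate toward a stilbene or be attacked by an ortho phenol under acid. The first real difficulty is that Cα carries two almost identical 2,4-dioxygenated aryl groups (rings A and C), so no reagent can distinguish them by size; its configuration has to come from a stereospecific addition to an alkene of defined geometry. The second is that C3 is remote from every other functional group and must be brought in already configured or set by a catalyst alone. The key step exploits the fact that O1 and C4 sit on the adjacent ring A carbons C8a and C4a, while C8, the other neighbour of C8a, is flanked by the O7 substituent. One iodide at C8a is therefore enough to attach the whole C4–C3–C2–O unit.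

## Logic of the disconnections

**23 to 22.** The six O–CH2Ph bonds of 22 are cut (five aryl ethers and the Cβ ether). One protecting group for all six hydroxyls allows a single final step and avoids any differentiation of phenols. The gain is that every earlier intermediate is free of oxidisable phenols. The demand is that hydrogenolysis cleaves only O–benzyl bonds; this is met because C2 and Cβ, the only other sp3 carbons bearing oxygen, are not benzylic.

**22 to 12 and 21.** The bonds C4–C4a and O1–C8a are cut, which removes the pyran and separates ring A with its complete side chain (12) from ring B with the C2–C3–C4 unit (21). The cut is placed here because C8a and C4a are adjacent, so a single C8a–I bond can direct both bond formations, and because C3 then arrives configured and is untouched. The gain is full convergence: two fragments of similar size, neither containing a ring that must be built. The demand is one alkylation only, at C4a and not at C8, and an aryl–oxygen reductive elimination that beats β-hydride elimination of a primary alkoxide.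

**12 to 11 to 10.** The C8a–I bond is traced to C8a–Br and the Cβ O–benzyl bond is cut. An aryl iodide could not survive the palladium-catalysed step that builds the side chain; a bromide can if the coupling partner is an iodide, and it is exchanged afterwards. The Cβ hydroxyl is capped because a free secondary carbinol is a hydride donor toward arylpalladium species in the annulation. The demand is a halogen exchange that tolerates five benzyl ethers and two stereocentres.

**10 to 6 and 8 (through 9).** The Cα–ring C bond and the Cβ–O bond (as Cβ–B) are cut, leading to an (E)-alkene and the ring C iodide. Both stereocentres then arise from one syn addition. The relative configuration follows from the alkene geometry and from which aryl group is on the alkene and which is added; the absolute configuration follows from the copper ligand. This answers the problem of the two look-alike aryl groups on Cα. The demand is borylcupration with copper at the benzylic carbon, stereoretentive transfer to palladium, and a palladium catalyst that inserts into C–I of 8 and not into C–Br of 6.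

**6 to 3 and 5; 3 to 2 to 1; 5 to 4; 8 to 7.** The Cα=Cβ double bond is cut into a ring A aldehyde and a two-carbon sulfone carrying ring D. This olefination needs no palladium, so the ring A bromide is safe, and it favours the (E)-isomer. The remaining cuts are a sulfur–carbon bond and O–benzyl bonds, reaching purchasable materials. The demand is that no excess base remains to move the double bond toward ring D.

**21 to 20 to 19 to 18.** The C–Br bond and then the acetate are traced back to a prochiral 2-aryl-propane-1,3-diol. The stereocentre is defined only by the difference between the two CH2 arms, so an enzyme that acylates one enantiotopic hydroxyl sets it in one step. The demand is that nothing equilibrates the two arms afterwards: no acyl migration before bromination, and no oxetane formation or loss of HBr when the acetate is removed.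

**18 to 17 to 15 and 16; 15 to 14 to 13.** The two C–O bonds of the diol come from a malonate, and the aryl–C bond is cut to an aryl iodide and 16. The iodide comes from 13 by iodination ortho to the phenol and benzylation. The demand is iodination at C6 of 13 and not at C4.

## Other disconnections considered

**Alternative 1:** The cut is in the side chain: Cα–ring C and Cβ–O are disconnected on a substrate that already contains the pyran, leading to the chroman-bearing (E)-alkene A2 and iodide 8. In the forward direction, borylcupration of A2 (CuCl, chiral N-heterocyclic carbene, NaOtBu, B2pin2) and palladium-catalysed coupling of the benzylic copper intermediate would give boronate A1; oxidation and hydrogenolysis would then give 23.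
- In its favour: the two adjacent stereocentres would be set in one catalytic step at the end.
- Better than the chosen plan: A2 carries no carbon–halogen bond, so palladium sees a single electrophile, whereas the chosen plan must spare the C–Br bond of 6. Neither benzylation of the Cβ hydroxyl nor a halogen exchange is needed, which saves two steps on that branch.
- Against it: the cut does not touch the pyran. A2 still requires a separate construction of the 3-aryl chroman with its C3 centre on a ring A that also carries a C6 aldehyde. The least efficient reaction of the synthesis (three components, two ortho-benzyloxy groups meeting at Cα) would be run on the most advanced material.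
- Comparison: on mechanism and stereocontrol the two plans are equal, since both use the same syn borylcupration and stereoretentive copper-to-palladium transfer, and the remote C3 centre of A2 should neither help nor harm. On step count the alternative is at best equal once the chroman synthesis is added. The chosen plan runs the three-component step early on a two-step alkene and builds the ring late.

**Alternative 2:** The cut is C3–C1' (ring B) together with a temporary C4–O2' bond, leading to the 2H-chromene A4 and the free iodophenol 14. In the forward direction, a palladium oxyarylation (Pd(OAc)2, chiral bisphosphine, Ag2CO3) would add the aryl group to C3 and the phenol oxygen to C4 from the same face, giving the cis-fused pterocarpan A3. Hydrogenolysis would then cleave the benzylic C4–O bond together with the benzyl ethers and give 23 directly.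
- Better than the chosen plan: ring B enters as 14, one step from 13, against seven steps to 21. The ring B phenol needs no protecting group, and the last step does double duty.
- Equal: the cis ring fusion follows from the syn mechanism and is irrelevant in the end, because C4 finishes as CH2.
- Against it: C3 is created in the key step. Its absolute configuration would rest on face selection by a chiral ligand in a cationic Heck-type carbopalladation of a chromene, for which high and general selectivity cannot be relied on. Because the side chain is already chiral, any shortfall would appear as a C3 diastereomer that is hard to remove. A4 needs a C8a phenol and a pyran-forming annulation on the arene carrying the side chain, with the same C4a-versus-C8 question as the chosen plan but no handle to decide it. Silver is consumed in stoichiometric amount.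
- Comparison: the chosen plan is longer on the ring B branch, but it imports C3 from an enzymatically desymmetrised fragment and forms no stereocentre in the key step, so it is the safer plan for a single enantiomer.

**Alternative 3:** The cut is C3–C4 and O1–C2, leading to the ring A sulfone A6 and the arylacetaldehyde A7. In the forward direction, base would release an o-quinone methide from A6 (C4 exocyclic, O1 as carbonyl oxygen). The enamine formed from A7 and a diarylprolinol silyl ether would attack it at C4, and hemiacetal closure would give the 2-chromanol A5. An ionic reduction (silane, Lewis acid) would then remove the anomeric hydroxyl to reach 22.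
- Better than the chosen plan: the aminocatalytic annulation of o-quinone methides with aldehydes is an established reaction type, whereas the chosen key step has no direct precedent for this ring size. No transition metal is needed, and A7 is a shorter fragment than 21.
- Against it: C3 is formed in the key step next to a masked aldehyde and an aryl group, so it can epimerise through the open hydroxy aldehyde until the lactol is reduced. A7 is an enolisable arylacetaldehyde prone to self-condensation. The methide from A6 is unsubstituted at C4 and so less stabilised than the aryl-substituted cases where the method is strongest, although the C7 benzyloxy group para to C4a helps. A6 needs a phenol at C8a and a one-carbon unit at C4a on the fully elaborated ring A, at least three extra steps on the most valuable intermediate. The lactol reduction adds a step and exposes six benzyl ethers and electron-rich rings to a Lewis acid.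
- Comparison: on precedent the alternative is better; on configurational security of C3 and on the number of steps after ring closure the chosen plan is better; in convergence the two are equal.

Key step: step 16

Assumption: 1, 4, 7, 13 and 16 are taken as purchasable.
Assumption: ring C is introduced as the iodide 8, because a ring C bromide could not be distinguished by palladium from the ring A C–Br bond of 6; the ring A bromide is exchanged for iodide only afterwards (step 8).
Assumption: the lipase of step 13 acylates the enantiotopic CH2OH group that leads to (S)-19. The descriptors (R) of 21 and (3R) of 22 and 23 describe the same arrangement, because CH2Br becomes C4 and CH2OH becomes C2.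

## Route

Step 1
Reactants: 1 2-[4-(benzyloxy)phenyl]ethan-1-ol
Product: 2 5-({2-[4-(benzyloxy)phenyl]ethyl}sulfanyl)-1-phenyl-1H-tetrazole
Conditions: 1-phenyl-1H-tetrazole-5-thiol, PPh3, DIAD, THF, 0 °C → rt
Reagents that add atoms: 1-phenyl-1H-tetrazole-5-thiol, Sc1nnnn1-c1ccccc1
Why: Mitsunobu thioetherification; the acidic tetrazole thiol displaces the alkoxyphosphonium ion at the primary carbon by SN2, and the benzyl ether is inert.

Step 2
Reactants: 2 5-({2-[4-(benzyloxy)phenyl]ethyl}sulfanyl)-1-phenyl-1H-tetrazole
Product: 3 5-({2-[4-(benzyloxy)phenyl]ethyl}sulfonyl)-1-phenyl-1H-tetrazole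
Conditions: H2O2 (30 %), (NH4)6Mo7O24·4H2O (cat.), EtOH, 0 °C → rt
Reagents that add atoms: hydrogen peroxide, OO
Why: Molybdate-catalysed peroxide oxidation of sulfide to sulfone, the standard entry to Julia–Kocienski reagents; the benzyloxyarene is not oxidised under these conditions.

Step 3
Reactants: 4 4-bromo-2-hydroxybenzaldehyde
Product: 5 2-(benzyloxy)-4-bromobenzaldehyde
Conditions: BnBr, K2CO3, DMF, rt
Reagents that add atoms: benzyl bromide, BrCc1ccccc1
Why: Williamson etherification of the phenoxide; the aldehyde and the aryl bromide are unaffected.

Step 4
Reactants: 3 5-({2-[4-(benzyloxy)phenyl]ethyl}sulfonyl)-1-phenyl-1H-tetrazole; 5 2-(benzyloxy)-4-bromobenzaldehyde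
Product: 6 (E)-2-(benzyloxy)-1-{3-[4-(benzyloxy)phenyl]prop-1-en-1-yl}-4-bromobenzene
Conditions: 3, KN(SiMe3)2 (1.0 equiv), DME, −60 °C; then 5, −60 °C → rt
Reagents that add atoms: none
Why: Julia–Kocienski olefination; the metalated sulfone adds to the aldehyde, Smiles rearrangement and anti loss of SO2 and tetrazololate should give mainly the (E)-alkene. Exactly one equivalent of base is used so that none remains to move the double bond toward ring D; no palladium is involved, so the C–Br bond is safe.

Step 5
Reactants: 7 4-iodobenzene-1,3-diol (4-iodoresorcinol)
Product: 8 2,4-bis(benzyloxy)-1-iodobenzene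
Conditions: BnBr, K2CO3, DMF, 50 °C
Reagents that add atoms: benzyl bromide, BrCc1ccccc1
Why: Double Williamson etherification; the aryl iodide is stable to carbonate.

Step 6
Reactants: 6 (E)-2-(benzyloxy)-1-{3-[4-(benzyloxy)phenyl]prop-1-en-1-yl}-4-bromobenzene; 8 2,4-bis(benzyloxy)-1-iodobenzene
Product: 10 (1R,2R)-1-[2-(benzyloxy)-4-bromophenyl]-1-[2,4-bis(benzyloxy)phenyl]-3-[4-(benzyloxy)phenyl]propan-2-ol, via the (1R,2R) C2 pinacol boronate 9 (not isolated)
Conditions: B2pin2, CuCl/chiral imidazolinium salt (5 mol %), PdCl2(dppf) (3 mol %), NaOtBu, THF/toluene, 0 °C → rt; then NaOH, H2O2, THF/H2O, 0 °C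
Reagents that add atoms: bis(pinacolato)diboron, CC1(C)OB(B2OC(C)(C)C(C)(C)O2)OC1(C)C (boron of 9); hydrogen peroxide, OO (oxygen of 10)
Why: Copper/palladium three-component arylboration of an alkenylarene: the chiral carbene–copper boryl adds syn with boron at C2 and copper at benzylic C1, on the alkene face that is Re at C2 and Si at C1 (selected by the ligand); the benzylic copper transfers to the arylpalladium iodide from 8 with retention and reductive elimination forms C1–ring C. Both stereocentres thus come from one syn addition to the (E)-alkene (relative configuration from the geometry, absolute from the ligand), and oxidation of C–B proceeds with retention. The bisphosphine palladium catalyst should insert into the C–I bond of 8 well before the ring A C–Br bond.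

Step 7
Reactants: 10 (1R,2R)-1-[2-(benzyloxy)-4-bromophenyl]-1-[2,4-bis(benzyloxy)phenyl]-3-[4-(benzyloxy)phenyl]propan-2-ol
Product: 11 2-(benzyloxy)-1-{(1R,2R)-2-(benzyloxy)-1-[2,4-bis(benzyloxy)phenyl]-3-[4-(benzyloxy)phenyl]propyl}-4-bromobenzene
Conditions: NaH, BnBr, Bu4NI (cat.), DMF, 0 °C → rt
Reagents that add atoms: benzyl bromide, BrCc1ccccc1
Why: Williamson benzylation of the secondary alkoxide; it removes the carbinol that would act as a hydride donor toward arylpalladium in step 16 and keeps the final deprotection to one operation. NaH does not deprotonate the diarylmethine, so both stereocentres are untouched.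

Step 8
Reactants: 11 2-(benzyloxy)-1-{(1R,2R)-2-(benzyloxy)-1-[2,4-bis(benzyloxy)phenyl]-3-[4-(benzyloxy)phenyl]propyl}-4-bromobenzene
Product: 12 2-(benzyloxy)-1-{(1R,2R)-2-(benzyloxy)-1-[2,4-bis(benzyloxy)phenyl]-3-[4-(benzyloxy)phenyl]propyl}-4-iodobenzene
Conditions: CuI (10 mol %), trans-N,N'-dimethylcyclohexane-1,2-diamine (20 mol %), NaI, 1,4-dioxane, 110 °C
Reagents that add atoms: sodium iodide, [Na+].[I-]
Why: Copper-catalysed aromatic Finkelstein exchange, driven by the low solubility of NaBr in dioxane; benzyl ethers and sp3 stereocentres are inert to these neutral conditions.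

Step 9
Reactants: 13 2,3-dimethoxyphenol
Product: 14 6-iodo-2,3-dimethoxyphenol
Conditions: NIS (1.0 equiv), MeCN, −20 → 0 °C
Reagents that add atoms: N-iodosuccinimide, O=C1CCC(=O)N1I
Why: Electrophilic iodination; C6 is ortho to the free hydroxyl and para to the 3-methoxy group, whereas C4 is shielded by the in-plane 3-methoxy group, so substitution at C6 is expected.

Step 10
Reactants: 14 6-iodo-2,3-dimethoxyphenol
Product: 15 2-(benzyloxy)-1-iodo-3,4-dimethoxybenzene
Conditions: BnBr, K2CO3, DMF, rt
Reagents that add atoms: benzyl bromide, BrCc1ccccc1
Why: Williamson etherification of the hindered but acidic phenol.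

Step 11
Reactants: 15 2-(benzyloxy)-1-iodo-3,4-dimethoxybenzene; 16 diethyl malonate
Product: 17 diethyl 2-[2-(benzyloxy)-3,4-dimethoxyphenyl]propanedioate
Conditions: CuI (10 mol %), 2-picolinic acid (20 mol %), Cs2CO3, 1,4-dioxane, 60 °C
Reagents that add atoms: none
Why: Copper-catalysed α-arylation of a malonate with an aryl iodide (Hurtley-type coupling); an ortho alkoxy group is tolerated and the product is protected from diarylation as its enolate.

Step 12
Reactants: 17 diethyl 2-[2-(benzyloxy)-3,4-dimethoxyphenyl]propanedioate
Product: 18 2-[2-(benzyloxy)-3,4-dimethoxyphenyl]propane-1,3-diol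
Conditions: LiAlH4, THF, 0 °C → rt (17 added to the hydride)
Reagents that add atoms: none
Why: Hydride reduction of both esters; inverse addition to excess hydride limits enolate formation, which would otherwise stall the reduction. The product is prochiral.

Step 13
Reactants: 18 2-[2-(benzyloxy)-3,4-dimethoxyphenyl]propane-1,3-diol
Product: 19 (S)-2-[2-(benzyloxy)-3,4-dimethoxyphenyl]-3-hydroxypropyl acetate
Conditions: lipase from Burkholderia cepacia (Amano PS, immobilised), vinyl acetate, tBuOMe, 25 °C
Reagents that add atoms: vinyl acetate, CC(=O)OC=C
Why: Enzymatic desymmetrisation of a prochiral 2-aryl-1,3-diol; the lipase acylates one enantiotopic hydroxymethyl group and the enol ester makes the transfer irreversible. The stereocentre is set by the enzyme, and slow over-acylation of the minor enantiomer should raise the enantiomeric purity of the monoacetate.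

Step 14
Reactants: 19 (S)-2-[2-(benzyloxy)-3,4-dimethoxyphenyl]-3-hydroxypropyl acetate
Product: 20 (R)-3-bromo-2-[2-(benzyloxy)-3,4-dimethoxyphenyl]propyl acetate
Conditions: CBr4, PPh3, CH2Cl2, 0 °C
Reagents that add atoms: carbon tetrabromide, BrC(Br)(Br)Br
Why: Appel bromination by SN2 at the primary carbon. The stereocentre is not touched; its descriptor changes only because CH2Br outranks CH2OAc. Bromination fixes the two arms before any acyl migration can scramble them.

Step 15
Reactants: 20 (R)-3-bromo-2-[2-(benzyloxy)-3,4-dimethoxyphenyl]propyl acetate
Product: 21 (R)-3-bromo-2-[2-(benzyloxy)-3,4-dimethoxyphenyl]propan-1-ol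
Conditions: HCl (0.2 equiv), MeOH, 0 °C → rt
Reagents that add atoms: none
Why: Acid-catalysed transesterification; no alkoxide is formed, so neither oxetane closure (which would give an achiral intermediate) nor loss of HBr toward the allylic alcohol can occur.

Step 16
Reactants: 12 2-(benzyloxy)-1-{(1R,2R)-2-(benzyloxy)-1-[2,4-bis(benzyloxy)phenyl]-3-[4-(benzyloxy)phenyl]propyl}-4-iodobenzene; 21 (R)-3-bromo-2-[2-(benzyloxy)-3,4-dimethoxyphenyl]propan-1-ol
Product: 22 (3R)-7-(benzyloxy)-3-[2-(benzyloxy)-3,4-dimethoxyphenyl]-6-{(1R,2R)-2-(benzyloxy)-1-[2,4-bis(benzyloxy)phenyl]-3-[4-(benzyloxy)phenyl]propyl}-3,4-dihydro-2H-chromene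
Conditions: Pd(OAc)2 (10 mol %), XPhos (20 mol %), norbornene (1 equiv), Cs2CO3 (3 equiv), 1,4-dioxane, 100 °C; 21 (2 equiv) added slowly
Reagents that add atoms: none
Why: Proposed new method: zerovalent palladium inserts into the C8a–I bond of 12, norbornene inserts, and base-assisted C–H palladation at C4a gives the five-membered aryl–norbornyl palladacycle; the primary C–Br bond of 21 adds oxidatively to give tetravalent palladium, and reductive elimination forms C4–C4a. Norbornene then leaves by β-carbon elimination, which returns a divalent arylpalladium species at C8a; its pendant hydroxyl is deprotonated by Cs2CO3 and C–O reductive elimination from the seven-membered oxapalladacycle forms O1–C8a, so the pyran is closed by an intermolecular C–C bond formation followed by an intramolecular aryl–oxygen bond formation. The closest known reaction types are the palladium/norbornene ortho-alkylation with ipso-etherification of aryl iodides by epoxides, which gives 2,3-dihydrobenzofurans, and the analogous annulation with N-protected bromoalkylamines, which gives indolines and tetrahydroquinolines; the six-membered oxygen ring and the free bromo alcohol are the new elements. No stereocentre is formed: C3 comes from 21 and no bond to it is made or broken. The step needs a single alkylation at C4a; C8–H lies between the palladium-bearing carbon and the C7 benzyloxy group, whose CH2Ph arm is turned toward C8 by the bulky C6 substituent, so palladation there should be disfavoured, and the iodide is para to the side chain and therefore unhindered. It also needs C–O reductive elimination to outrun β-hydride elimination of the arylpalladium alkoxide, which the bulky biarylphosphine and the intramolecular setting favour. Slow addition of 21 and sparingly soluble Cs2CO3 in dioxane keep the free alkoxide low, so that oxetane formation and loss of HBr should stay minor.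

Step 17
Reactants: 22 (3R)-7-(benzyloxy)-3-[2-(benzyloxy)-3,4-dimethoxyphenyl]-6-{(1R,2R)-2-(benzyloxy)-1-[2,4-bis(benzyloxy)phenyl]-3-[4-(benzyloxy)phenyl]propyl}-3,4-dihydro-2H-chromene
Product: 23 (3R)-6-[(1R,2R)-1-(2,4-dihydroxyphenyl)-2-hydroxy-3-(4-hydroxyphenyl)propyl]-3-(2-hydroxy-3,4-dimethoxyphenyl)-3,4-dihydro-2H-chromen-7-ol
Conditions: H2 (1 atm), Pd/C (10 %), EtOAc/MeOH, rt
Reagents that add atoms: none
Why: Hydrogenolysis of six benzyl ethers; C2 and Cβ, the only other sp3 carbons bearing oxygen, are not benzylic, so only the protecting groups should be cleaved and the three stereocentres are untouched. Neutral conditions avoid acid-promoted reactions of the Cβ hydroxyl.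

## Compound list

1 | 2-[4-(benzyloxy)phenyl]ethan-1-ol | OCCc1ccc(OCc2ccccc2)cc1 | starting material
2 | 5-({2-[4-(benzyloxy)phenyl]ethyl}sulfanyl)-1-phenyl-1H-tetrazole | c1ccc(COc2ccc(CCSc3nnnn3-c3ccccc3)cc2)cc1 | intermediate
3 | 5-({2-[4-(benzyloxy)phenyl]ethyl}sulfonyl)-1-phenyl-1H-tetrazole | O=S(=O)(CCc1ccc(OCc2ccccc2)cc1)c1nnnn1-c1ccccc1 | intermediate
4 | 4-bromo-2-hydroxybenzaldehyde | O=Cc1ccc(Br)cc1O | starting material
5 | 2-(benzyloxy)-4-bromobenzaldehyde | O=Cc1ccc(Br)cc1OCc1ccccc1 | intermediate
6 | (E)-2-(benzyloxy)-1-{3-[4-(benzyloxy)phenyl]prop-1-en-1-yl}-4-bromobenzene | Brc1ccc(/C=C/Cc2ccc(OCc3ccccc3)cc2)c(OCc2ccccc2)c1 | intermediate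
7 | 4-iodobenzene-1,3-diol | Oc1ccc(I)c(O)c1 | starting material
8 | 2,4-bis(benzyloxy)-1-iodobenzene | Ic1ccc(OCc2ccccc2)cc1OCc1ccccc1 | intermediate
9 | 2-{(1R,2R)-1-[2-(benzyloxy)-4-bromophenyl]-1-[2,4-bis(benzyloxy)phenyl]-3-[4-(benzyloxy)phenyl]propan-2-yl}-4,4,5,5-tetramethyl-1,3,2-dioxaborolane | Brc1ccc([C@@H](c2ccc(OCc3ccccc3)cc2OCc2ccccc2)[C@H](B2OC(C)(C)C(C)(C)O2)Cc2ccc(OCc3ccccc3)cc2)c(OCc2ccccc2)c1 | intermediate
10 | (1R,2R)-1-[2-(benzyloxy)-4-bromophenyl]-1-[2,4-bis(benzyloxy)phenyl]-3-[4-(benzyloxy)phenyl]propan-2-ol | Brc1ccc([C@@H](c2ccc(OCc3ccccc3)cc2OCc2ccccc2)[C@H](O)Cc2ccc(OCc3ccccc3)cc2)c(OCc2ccccc2)c1 | intermediate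
11 | 2-(benzyloxy)-1-{(1R,2R)-2-(benzyloxy)-1-[2,4-bis(benzyloxy)phenyl]-3-[4-(benzyloxy)phenyl]propyl}-4-bromobenzene | Brc1ccc([C@@H](c2ccc(OCc3ccccc3)cc2OCc2ccccc2)[C@H](OCc2ccccc2)Cc2ccc(OCc3ccccc3)cc2)c(OCc2ccccc2)c1 | intermediate
12 | 2-(benzyloxy)-1-{(1R,2R)-2-(benzyloxy)-1-[2,4-bis(benzyloxy)phenyl]-3-[4-(benzyloxy)phenyl]propyl}-4-iodobenzene | Ic1ccc([C@@H](c2ccc(OCc3ccccc3)cc2OCc2ccccc2)[C@H](OCc2ccccc2)Cc2ccc(OCc3ccccc3)cc2)c(OCc2ccccc2)c1 | intermediate
13 | 2,3-dimethoxyphenol | COc1cccc(O)c1OC | starting material
14 | 6-iodo-2,3-dimethoxyphenol | COc1ccc(I)c(O)c1OC | intermediate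
15 | 2-(benzyloxy)-1-iodo-3,4-dimethoxybenzene | COc1ccc(I)c(OCc2ccccc2)c1OC | intermediate
16 | diethyl malonate | CCOC(=O)CC(=O)OCC | starting material
17 | diethyl 2-[2-(benzyloxy)-3,4-dimethoxyphenyl]propanedioate | CCOC(=O)C(C(=O)OCC)c1ccc(OC)c(OC)c1OCc1ccccc1 | intermediate
18 | 2-[2-(benzyloxy)-3,4-dimethoxyphenyl]propane-1,3-diol | OCC(CO)c1ccc(OC)c(OC)c1OCc1ccccc1 | intermediate
19 | (S)-2-[2-(benzyloxy)-3,4-dimethoxyphenyl]-3-hydroxypropyl acetate | CC(=O)OC[C@H](CO)c1ccc(OC)c(OC)c1OCc1ccccc1 | intermediate
20 | (R)-3-bromo-2-[2-(benzyloxy)-3,4-dimethoxyphenyl]propyl acetate | CC(=O)OC[C@H](CBr)c1ccc(OC)c(OC)c1OCc1ccccc1 | intermediate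
21 | (R)-3-bromo-2-[2-(benzyloxy)-3,4-dimethoxyphenyl]propan-1-ol | OC[C@H](CBr)c1ccc(OC)c(OC)c1OCc1ccccc1 | intermediate
22 | (3R)-7-(benzyloxy)-3-[2-(benzyloxy)-3,4-dimethoxyphenyl]-6-{(1R,2R)-2-(benzyloxy)-1-[2,4-bis(benzyloxy)phenyl]-3-[4-(benzyloxy)phenyl]propyl}-3,4-dihydro-2H-chromene | COc1ccc([C@@H]2COc3cc(OCc4ccccc4)c([C@@H](c4ccc(OCc5ccccc5)cc4OCc4ccccc4)[C@H](OCc4ccccc4)Cc4ccc(OCc5ccccc5)cc4)cc3C2)c(OCc2ccccc2)c1OC | intermediate
23 | (3R)-6-[(1R,2R)-1-(2,4-dihydroxyphenyl)-2-hydroxy-3-(4-hydroxyphenyl)propyl]-3-(2-hydroxy-3,4-dimethoxyphenyl)-3,4-dihydro-2H-chromen-7-ol | COc1ccc([C@@H]2COc3cc(O)c([C@@H](c4ccc(O)cc4O)[C@H](O)Cc4ccc(O)cc4)cc3C2)c(O)c1OC | target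

## Step count and least certain steps

Total: 17 steps (the arylboration with oxidative work-up counted as one). Longest linear sequence: 9 steps, from 13 through steps 9–17 to 23.

**Key step (step 16).** The process most likely to fail is the selection between the two ortho C–H bonds and between one and two alkylations. A benzyloxy group is only a medium-sized guard for C8, so a second palladation there after the first alkylation would lead to double alkylation or to norbornene-containing by-products. Next in likelihood is β-hydride elimination of the arylpalladium alkoxide, which would reduce C8a and oxidise the carbinol of the chain. Third is base-induced loss of HBr or oxetane closure of 21 before it reaches the palladacycle; the oxetane is achiral, so any product formed through it would be racemic at C3. A bridgehead-substituted norbornene, which speeds β-carbon elimination after a single alkylation, is the first change of conditions to try.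

The fallback abandons palladium/norbornene catalysis and uses known reactions. It sets out from 11 and 21 and returns at 22. Hydroxylation of the C–Br bond of 11 (Pd2(dba)3, tBuXPhos, KOH, dioxane/water) should give the C8a phenol analogue of 11, F1. Amine-catalysed ortho-bromination (N-bromosuccinimide, catalytic iPr2NH, CH2Cl2) is expected to occur on the free phenol at the unflanked ortho position para to the benzyloxy group and give the C4a-bromophenol F2. Mitsunobu etherification of F2 with 21 forms O1–C2 and gives the bromo ether F3. Zinc insertion into the primary C–Br bond (Zn, LiCl, THF) and intramolecular Negishi coupling with the aryl bromide (Pd(OAc)2, SPhos) form C4–C4a and give 22. This costs four steps in place of steps 8 and 16.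

**Step 6.** Three processes threaten this step: competing oxidative addition at the ring A C–Br bond, which would lead to oligomers; base-induced migration of the double bond of 6 toward ring D before borylcupration, which would give the regioisomeric adduct; and slow transfer and reductive elimination, because two ortho-benzyloxy aryl groups meet at Cα. Insufficient face selection would show up as the enantiomer, since the relative configuration is fixed by the mechanism.

The fallback uses neither palladium nor strong base on the alkene and remains stereospecific; anti addition to the (Z)-alkene gives the same diastereomer as syn addition to the (E)-alkene. It sets out from 1 and 5 and returns at 10. Appel bromination of 1 gives 1-(benzyloxy)-4-(2-bromoethyl)benzene F4, and PPh3 in hot toluene gives the phosphonium bromide F5. A salt-free Wittig reaction with 5 (NaN(SiMe3)2 in slight deficiency, THF, −78 °C) should give mainly the (Z)-alkene F6. Jacobsen epoxidation with the appropriate enantiomer of [N,N'-bis(3,5-di-tert-butylsalicylidene)-1,2-cyclohexanediamine]manganese chloride and buffered NaOCl should give the cis-epoxide F7, (2S,3R). The arylmagnesium reagent made from 8 with iPrMgCl·LiCl, with catalytic CuI, is expected to open F7 at the benzylic carbon with inversion and give 10.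

**Step 13.** The sense and the level of enantiotopic-group selection by the lipase may be unsatisfactory, because the ortho-benzyloxy group makes the aryl substituent much bulkier than in the 2-phenyl diols for which the enzyme is reliable; slow 1,3-acyl migration in 19 would erode the result further.

The fallback replaces the enzyme with a small-molecule catalyst whose enantiomer can be chosen. It sets out from 18 and returns at 21. Desymmetrising benzoylation with a dinuclear zinc catalyst (Et2Zn, the appropriate enantiomer of the ProPhenol ligand, vinyl benzoate, THF) should give the (S)-monobenzoate F8. Appel bromination gives the (R)-bromo benzoate F9, and brief methanolysis (catalytic NaOMe, MeOH, 0 °C, stopped early) gives 21.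

**Step 17.** Cleavage of the hindered secondary benzyl ether at Cβ is likely to lag behind the five aryl ethers, so that partly protected material persists; pushing the reaction risks saturation of the electron-rich rings, and the free polyphenol may bind to the catalyst and oxidise on work-up.

The fallback changes the reaction class to a Lewis-acid dealkylation with a cation scavenger: BCl3 and pentamethylbenzene in CH2Cl2 at −78 °C, which removes benzyl groups as benzylpentamethylbenzene and is expected to spare the two methyl ethers at that temperature. It sets out from 22 and returns at 23; no new compound is formed on this way (F0).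

## Further compounds

F1 | step 16 | 3-(benzyloxy)-4-{2-(benzyloxy)-1-[2,4-bis(benzyloxy)phenyl]-3-[4-(benzyloxy)phenyl]propyl}phenol, side-chain configuration as in 11 | Oc1ccc([C@@H](c2ccc(OCc3ccccc3)cc2OCc2ccccc2)[C@H](OCc2ccccc2)Cc2ccc(OCc3ccccc3)cc2)c(OCc2ccccc2)c1
F2 | step 16 | 5-(benzyloxy)-2-bromo-4-{2-(benzyloxy)-1-[2,4-bis(benzyloxy)phenyl]-3-[4-(benzyloxy)phenyl]propyl}phenol, side-chain configuration as in 11 | Oc1cc(OCc2ccccc2)c([C@@H](c2ccc(OCc3ccccc3)cc2OCc2ccccc2)[C@H](OCc2ccccc2)Cc2ccc(OCc3ccccc3)cc2)cc1Br
F3 | step 16 | (2R)-3-bromo-2-[2-(benzyloxy)-3,4-dimethoxyphenyl]propyl ether of F2 | BrC[C@@H](COc1cc(OCc2ccccc2)c([C@@H](c2ccc(OCc3ccccc3)cc2OCc2ccccc2)[C@H](OCc2ccccc2)Cc2ccc(OCc3ccccc3)cc2)cc1Br)c1ccc(OC)c(OC)c1OCc1ccccc1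
F4 | step 6 | 1-(benzyloxy)-4-(2-bromoethyl)benzene | BrCCc1ccc(OCc2ccccc2)cc1
F5 | step 6 | {2-[4-(benzyloxy)phenyl]ethyl}triphenylphosphonium bromide | [Br-].c1ccc(COc2ccc(CC[P+](c3ccccc3)(c3ccccc3)c3ccccc3)cc2)cc1
F6 | step 6 | (Z)-2-(benzyloxy)-1-{3-[4-(benzyloxy)phenyl]prop-1-en-1-yl}-4-bromobenzene | Brc1ccc(/C=C\Cc2ccc(OCc3ccccc3)cc2)c(OCc2ccccc2)c1
F7 | step 6 | (2S,3R)-2-[2-(benzyloxy)-4-bromophenyl]-3-[4-(benzyloxy)benzyl]oxirane | Brc1ccc([C@@H]2O[C@@H]2Cc2ccc(OCc3ccccc3)cc2)c(OCc2ccccc2)c1
F8 | step 13 | (S)-2-[2-(benzyloxy)-3,4-dimethoxyphenyl]-3-hydroxypropyl benzoate | O=C(OC[C@H](CO)c1ccc(OC)c(OC)c1OCc1ccccc1)c1ccccc1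
F9 | step 13 | (R)-3-bromo-2-[2-(benzyloxy)-3,4-dimethoxyphenyl]propyl benzoate | O=C(OC[C@H](CBr)c1ccc(OC)c(OC)c1OCc1ccccc1)c1ccccc1
F0 | step 17 | none | none
A1 | alternative 1 | Cβ pinacol boronate of the perbenzylated target, (3R) chroman with (1R,2R) side chain | COc1ccc([C@@H]2COc3cc(OCc4ccccc4)c([C@@H](c4ccc(OCc5ccccc5)cc4OCc4ccccc4)[C@H](B4OC(C)(C)C(C)(C)O4)Cc4ccc(OCc5ccccc5)cc4)cc3C2)c(OCc2ccccc2)c1OC
A2 | alternative 1 | (3R)-7-(benzyloxy)-3-[2-(benzyloxy)-3,4-dimethoxyphenyl]-6-{(E)-3-[4-(benzyloxy)phenyl]prop-1-en-1-yl}-3,4-dihydro-2H-chromene | COc1ccc([C@@H]2COc3cc(OCc4ccccc4)c(/C=C/Cc4ccc(OCc5ccccc5)cc4)cc3C2)c(OCc2ccccc2)c1OC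
A3 | alternative 2 | (6aR,11aR) cis-fused pterocarpan carrying the perbenzylated side chain and the 3,4-dimethoxy pattern of ring B | COc1ccc2c(c1OC)O[C@H]3c4cc([C@@H](c5ccc(OCc6ccccc6)cc5OCc5ccccc5)[C@H](OCc5ccccc5)Cc5ccc(OCc6ccccc6)cc5)c(OCc5ccccc5)cc4OC[C@@H]23
A4 | alternative 2 | 7-(benzyloxy)-6-{2-(benzyloxy)-1-[2,4-bis(benzyloxy)phenyl]-3-[4-(benzyloxy)phenyl]propyl}-2H-chromene, side-chain configuration as in 11 | C1=Cc2cc([C@@H](c3ccc(OCc4ccccc4)cc3OCc3ccccc3)[C@H](OCc3ccccc3)Cc3ccc(OCc4ccccc4)cc3)c(OCc3ccccc3)cc2OC1
A5 | alternative 3 | perbenzylated (3R)-3-aryl-chroman-2-ol, mixture of C2 anomers | COc1ccc([C@@H]2C(O)Oc3cc(OCc4ccccc4)c([C@@H](c4ccc(OCc5ccccc5)cc4OCc4ccccc4)[C@H](OCc4ccccc4)Cc4ccc(OCc5ccccc5)cc4)cc3C2)c(OCc2ccccc2)c1OC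
A6 | alternative 3 | 5-(benzyloxy)-2-[(4-methylbenzenesulfonyl)methyl]-4-{2-(benzyloxy)-1-[2,4-bis(benzyloxy)phenyl]-3-[4-(benzyloxy)phenyl]propyl}phenol, side-chain configuration as in 11 | Cc1ccc(S(=O)(=O)Cc2cc([C@@H](c3ccc(OCc4ccccc4)cc3OCc3ccccc3)[C@H](OCc3ccccc3)Cc3ccc(OCc4ccccc4)cc3)c(OCc3ccccc3)cc2O)cc1
A7 | alternative 3 | 2-[2-(benzyloxy)-3,4-dimethoxyphenyl]acetaldehyde | O=CCc1ccc(OC)c(OC)c1OCc1ccccc1
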